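Ring A of the flavonol is disconnected from an intact 2-aryl-3-oxy-4-pyranone (ring C). The feature exploited is the para pair of oxygens at C5 and C8 on a benzene ring fused through C4a-C8a, the signature of a chromium carbene benzannulation. In one operation a pyranonyl(methoxy)carbene Cr(CO)5 complex, ethynyl pinacolboronate and one CO ligand form C5-C6, C7-C8 and C8-C8a and close ring A. They deliver O5 as its methyl ether, O8 as a free phenol and boron at C7 as the handle for the 7-methoxy group. The carbene carbon enters early as the carboxyl carbon of a pyranone-3-carboxylate, so the pyranone is never halogenated or metalated.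

Key step: step 9

Remarks
- The target has no stereocentre and no configured double bond, so no stereocontrol is needed.
- Ar = 3,5-bis(benzyloxy)-4-methoxyphenyl.
- Chromenones carry flavone numbering. The monocyclic pyranones carry IUPAC pyran numbering. Pyran C3, pyran C2 and the exocyclic carboxyl or carbene carbon become C4a, C8a and C5.
- Assumption: the compounds marked as starting materials are bought. Metal carbonyl SMILES use cumulated double bonds, and the η6 complex is written as two dot-joined parts.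
- Halogenation followed by halogen-metal exchange was set aside as the entry to the carbene. Ring B is the most electron-rich arene and would be halogenated first. A pyranone metalated next to its carbonyl can also open by beta-elimination of the ring oxygen before it adds to Cr(CO)6.
- Global deprotection with a boron trihalide was set aside. The 4'-methoxy group lies between two oxygens and is the kind of crowded ether such reagents cleave.

Step 1
Reactants: 1 3,5-dihydroxy-4-methoxybenzoic acid
Product: 3 3,5-bis(benzyloxy)-4-methoxybenzoic acid, via benzyl ester 2 (not isolated)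
Conditions: BnBr (3.5 equiv), K2CO3, DMF, 60 °C; then KOH, MeOH/H2O, 70 °C; HCl
Reagents that add atoms: benzyl bromide, BrCc1ccccc1; potassium hydroxide, [K+].[OH-]
Why: Williamson alkylation of both phenols and the carboxylate, followed by saponification of the only ester, is routine and leaves the aryl benzyl and methyl ethers untouched.

Step 2
Reactants: 3 3,5-bis(benzyloxy)-4-methoxybenzoic acid
Product: 4 3,5-bis(benzyloxy)-4-methoxybenzoyl chloride
Conditions: (COCl)2, DMF (cat.), CH2Cl2, 0 °C to rt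
Reagents that add atoms: oxalyl chloride, O=C(Cl)C(=O)Cl
Why: Vilsmeier-catalysed acid chloride formation runs under mild conditions to which the aryl ethers are inert.

Step 3
Reactants: 5 tert-butyl 4-chloro-3-oxobutanoate; 6 benzyl alcohol
Product: 7 tert-butyl 4-(benzyloxy)-3-oxobutanoate
Conditions: NaH (2.2 equiv), THF, 0 °C to rt; then aq. HCl
Reagents that add atoms: none
Why: Williamson-type displacement of the 4-chloride by sodium benzyloxide on the preformed keto ester enolate is the standard entry to 4-alkoxyacetoacetates, and the tert-butyl ester resists transesterification.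

Step 4
Reactants: 7 tert-butyl 4-(benzyloxy)-3-oxobutanoate; 8 N,N-dimethylformamide dimethyl acetal
Product: 9 tert-butyl 4-(benzyloxy)-2-[(dimethylamino)methylidene]-3-oxobutanoate
Conditions: 8 (1.2 equiv), toluene, rt to 40 °C
Reagents that add atoms: none
Why: Enaminone formation by condensation with the amide acetal takes place at the doubly activated C2 methylene only, and the labile E/Z geometry has no consequence.

Step 5
Reactants: 9 tert-butyl 4-(benzyloxy)-2-[(dimethylamino)methylidene]-3-oxobutanoate; 4 3,5-bis(benzyloxy)-4-methoxybenzoyl chloride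
Product: 11 tert-butyl 5-(benzyloxy)-6-[3,5-bis(benzyloxy)-4-methoxyphenyl]-4-oxo-4H-pyran-3-carboxylate, via acylated enaminone 10 (not isolated)
Conditions: LiN(SiMe3)2 (2.3 equiv), THF, -78 °C; 4; then 2 M HCl, rt
Reagents that add atoms: none
Why: Only the C4 methylene can still be deprotonated, so a Claisen-type C-acylation of its lithium enolate gives the 1,3-diketone, and acid then closes the ring by addition-elimination of the enol oxygen at the enaminone carbon with loss of dimethylamine, the established 4-pyranone synthesis from enaminones and acid chlorides.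

Step 6
Reactants: 11 tert-butyl 5-(benzyloxy)-6-[3,5-bis(benzyloxy)-4-methoxyphenyl]-4-oxo-4H-pyran-3-carboxylate
Product: 12 5-(benzyloxy)-6-[3,5-bis(benzyloxy)-4-methoxyphenyl]-4-oxo-4H-pyran-3-carboxylic acid
Conditions: CF3CO2H/CH2Cl2 (1:3), 0 °C to rt
Reagents that add atoms: none
Why: Acidolysis of the tert-butyl ester (E1 loss of isobutene) avoids hydroxide, which would attack pyran C2 and open the ring, and benzyl ethers tolerate dilute trifluoroacetic acid at room temperature.

Step 7
Reactants: 12 5-(benzyloxy)-6-[3,5-bis(benzyloxy)-4-methoxyphenyl]-4-oxo-4H-pyran-3-carboxylic acid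
Product: 13 5-(benzyloxy)-6-[3,5-bis(benzyloxy)-4-methoxyphenyl]-4-oxo-4H-pyran-3-carbonyl chloride
Conditions: (COCl)2, DMF (cat.), CH2Cl2, 0 °C to rt; evaporate, use crude
Reagents that add atoms: oxalyl chloride, O=C(Cl)C(=O)Cl
Why: Vilsmeier-catalysed acid chloride formation is well known for 4-oxopyran- and chromone-carboxylic acids, whose acceptor-substituted ring carbonyl is too weakly nucleophilic to interfere.

Step 8
Reactants: 13 5-(benzyloxy)-6-[3,5-bis(benzyloxy)-4-methoxyphenyl]-4-oxo-4H-pyran-3-carbonyl chloride; 14 chromium hexacarbonyl, Cr(CO)6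
Product: 17 pentacarbonyl{methoxy[5-(benzyloxy)-6-[3,5-bis(benzyloxy)-4-methoxyphenyl]-4-oxo-4H-pyran-3-yl]methylidene}chromium, via disodium pentacarbonylchromate 15 (not isolated), via sodium acyl(pentacarbonyl)chromate 16 (not isolated)
Conditions: Cr(CO)6 (1.1 equiv), sodium naphthalenide NaC10H8 (2 equiv), THF, -78 to 0 °C; 13, -78 to -20 °C; MeOTf (1.0 equiv), -40 to 0 °C
Reagents that add atoms: methyl trifluoromethanesulfonate, COS(=O)(=O)C(F)(F)F
Why: Acylation of the pentacarbonylchromate dianion by an acid chloride and O-methylation of the acyl chromate, the carbanion-free variant of the Fischer carbene synthesis, is established for alkyl, alkenyl and aryl acid chlorides, needs no organometallic derivative of the sensitive pyranone, and one equivalent of MeOTf should reach the anionic acylate oxygen far faster than the neutral ring carbonyl.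

Step 9
Reactants: 17 pentacarbonyl{methoxy[5-(benzyloxy)-6-[3,5-bis(benzyloxy)-4-methoxyphenyl]-4-oxo-4H-pyran-3-yl]methylidene}chromium; 18 2-ethynyl-4,4,5,5-tetramethyl-1,3,2-dioxaborolane
Product: 20 3-(benzyloxy)-2-[3,5-bis(benzyloxy)-4-methoxyphenyl]-8-hydroxy-5-methoxy-7-(4,4,5,5-tetramethyl-1,3,2-dioxaborolan-2-yl)-4H-chromen-4-one, via tricarbonylchromium arene complex 19 (not isolated)
Conditions: 18 (2 equiv), THF (0.05 M), 50-55 °C, Ar; then air, CH2Cl2, rt
Reagents that add atoms: none
Why: Proposed new method: thermal loss of one cis CO from 17 (the vacant site can be held for a time by the C4 carbonyl oxygen as a hemilabile five-membered chelate) lets 18 bind and insert into the Cr=C bond, which forms C5-C6 and a chromium vinylcarbene, and CO then migrates to the new carbene carbon (C7-C8) to give an η4-vinylketene. Ring A closes by a thermal 6π electrocyclisation of the ketene carbon C8 onto pyran C2 (the future C8a), after which the C8a hydrogen moves to oxygen so that the cyclohexadienone becomes the C8 phenol, first bound to zerovalent chromium as 19, which air strips. The closest known reaction type is the Dötz benzannulation of alkenyl(methoxy)carbene Cr(CO)5 complexes with 1-alkynylboronates to give 4-methoxyphenol boronates; new here is a carbene on the carbon next to the carbonyl of a 4-pyranone, with the ring enol-ether double bond as the alkene partner. No stereocentre is formed. The step needs one orientation of the alkyne, CH bonded to the carbene carbon and C-B bonded to the inserted CO, and the terminal alkyne secures it sterically, because hydrogen takes the inner vinylcarbene position pressed against the CO ligands and the methoxy/pyranone end, while the bulky pinacol boronate sits on the outer carbon. Six-membered over five-membered ring formation is favoured by chromium, an oxygen rather than nitrogen donor on the carbene, an alkenyl rather than aryl carbene, and THF as solvent.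

Step 10
Reactants: 20 3-(benzyloxy)-2-[3,5-bis(benzyloxy)-4-methoxyphenyl]-8-hydroxy-5-methoxy-7-(4,4,5,5-tetramethyl-1,3,2-dioxaborolan-2-yl)-4H-chromen-4-one
Product: 21 3,8-bis(benzyloxy)-2-[3,5-bis(benzyloxy)-4-methoxyphenyl]-5-methoxy-7-(4,4,5,5-tetramethyl-1,3,2-dioxaborolan-2-yl)-4H-chromen-4-one
Conditions: BnBr (1.3 equiv), K2CO3, DMF, rt
Reagents that add atoms: benzyl bromide, BrCc1ccccc1
Why: Williamson benzylation of the only free phenol under anhydrous mild base is tolerated by the pinacol boronate and masks the oxidation-prone 4-methoxyphenol before peroxide is used.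

Step 11
Reactants: 21 3,8-bis(benzyloxy)-2-[3,5-bis(benzyloxy)-4-methoxyphenyl]-5-methoxy-7-(4,4,5,5-tetramethyl-1,3,2-dioxaborolan-2-yl)-4H-chromen-4-one
Product: 22 3,8-bis(benzyloxy)-2-[3,5-bis(benzyloxy)-4-methoxyphenyl]-7-hydroxy-5-methoxy-4H-chromen-4-one
Conditions: 30% H2O2, THF, NaH2PO4/Na2HPO4 buffer (pH 7), 0 °C to rt
Reagents that add atoms: hydrogen peroxide, OO
Why: Oxidation of an aryl boronate by hydroperoxide (1,2-shift of the aryl group from boron to oxygen, then hydrolysis) replaces boron by hydroxyl at the same carbon, and the buffered medium spares the fully etherified flavone.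

Step 12
Reactants: 22 3,8-bis(benzyloxy)-2-[3,5-bis(benzyloxy)-4-methoxyphenyl]-7-hydroxy-5-methoxy-4H-chromen-4-one
Product: 23 3,8-bis(benzyloxy)-2-[3,5-bis(benzyloxy)-4-methoxyphenyl]-5,7-dimethoxy-4H-chromen-4-one
Conditions: MeI, K2CO3, acetone, 50 °C
Reagents that add atoms: iodomethane, CI
Why: Williamson methylation of the single, acidic 7-hydroxyl group (para to the carbonyl-bearing C4a) has no competing site.

Step 13
Reactants: 23 3,8-bis(benzyloxy)-2-[3,5-bis(benzyloxy)-4-methoxyphenyl]-5,7-dimethoxy-4H-chromen-4-one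
Product: 24 8-(benzyloxy)-2-[3,5-bis(benzyloxy)-4-methoxyphenyl]-3,5-dihydroxy-7-methoxy-4H-chromen-4-one
Conditions: MgI2 (anhydrous, 5 equiv), Et2O/toluene, 80 °C; then H2O
Reagents that add atoms: none
Why: In this chelation-controlled ether cleavage magnesium binds the C4 carbonyl together with O5 or O3 and iodide removes the methyl or benzyl group by SN2, whereas the ethers at C7, C8, C3', C4' and C5' cannot chelate and should stay, as known for magnesium halide cleavage of aryl ethers ortho to a carbonyl group.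

Step 14
Reactants: 24 8-(benzyloxy)-2-[3,5-bis(benzyloxy)-4-methoxyphenyl]-3,5-dihydroxy-7-methoxy-4H-chromen-4-one
Product: 25 2-(3,5-dihydroxy-4-methoxyphenyl)-3,5,8-trihydroxy-7-methoxy-4H-chromen-4-one (target)
Conditions: H2 (1 atm), Pd/C, THF/MeOH, rt; work-up under N2
Reagents that add atoms: none
Why: Catalytic hydrogenolysis removes the three remaining aryl benzyl ethers under neutral conditions that leave both methyl ethers and the flavonol C2=C3 bond intact and suit the air-sensitive 5,8-hydroquinone.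

Compound list
1 | 3,5-dihydroxy-4-methoxybenzoic acid | COc1c(O)cc(C(=O)O)cc1O | starting material
2 | benzyl 3,5-bis(benzyloxy)-4-methoxybenzoate | COc1c(OCc2ccccc2)cc(C(=O)OCc2ccccc2)cc1OCc1ccccc1 | intermediate
3 | 3,5-bis(benzyloxy)-4-methoxybenzoic acid | COc1c(OCc2ccccc2)cc(C(=O)O)cc1OCc1ccccc1 | intermediate
4 | 3,5-bis(benzyloxy)-4-methoxybenzoyl chloride | COc1c(OCc2ccccc2)cc(C(=O)Cl)cc1OCc1ccccc1 | intermediate
5 | tert-butyl 4-chloro-3-oxobutanoate | CC(C)(C)OC(=O)CC(=O)CCl | starting material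
6 | benzyl alcohol | OCc1ccccc1 | starting material
7 | tert-butyl 4-(benzyloxy)-3-oxobutanoate | CC(C)(C)OC(=O)CC(=O)COCc1ccccc1 | intermediate
8 | N,N-dimethylformamide dimethyl acetal | COC(OC)N(C)C | starting material
9 | tert-butyl 4-(benzyloxy)-2-[(dimethylamino)methylidene]-3-oxobutanoate (E/Z labile) | CC(C)(C)OC(=O)C(=CN(C)C)C(=O)COCc1ccccc1 | intermediate
10 | tert-butyl 4-(benzyloxy)-5-[3,5-bis(benzyloxy)-4-methoxyphenyl]-2-[(dimethylamino)methylidene]-3,5-dioxopentanoate (enolisable, C4 configurationally labile) | CC(C)(C)OC(=O)C(=CN(C)C)C(=O)C(OCc1ccccc1)C(=O)c1cc(OCc2ccccc2)c(OC)c(OCc2ccccc2)c1 | intermediate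
11 | tert-butyl 5-(benzyloxy)-6-[3,5-bis(benzyloxy)-4-methoxyphenyl]-4-oxo-4H-pyran-3-carboxylate | CC(C)(C)OC(=O)c1coc(-c2cc(OCc3ccccc3)c(OC)c(OCc3ccccc3)c2)c(OCc2ccccc2)c1=O | intermediate
12 | 5-(benzyloxy)-6-[3,5-bis(benzyloxy)-4-methoxyphenyl]-4-oxo-4H-pyran-3-carboxylic acid | OC(=O)c1coc(-c2cc(OCc3ccccc3)c(OC)c(OCc3ccccc3)c2)c(OCc2ccccc2)c1=O | intermediate
13 | 5-(benzyloxy)-6-[3,5-bis(benzyloxy)-4-methoxyphenyl]-4-oxo-4H-pyran-3-carbonyl chloride | ClC(=O)c1coc(-c2cc(OCc3ccccc3)c(OC)c(OCc3ccccc3)c2)c(OCc2ccccc2)c1=O | intermediate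
14 | chromium hexacarbonyl, Cr(CO)6 | O=C=[Cr](=C=O)(=C=O)(=C=O)(=C=O)=C=O | starting material
15 | disodium pentacarbonylchromate, Na2Cr(CO)5 | [Na+].[Na+].O=C=[Cr-2](=C=O)(=C=O)(=C=O)=C=O | intermediate
16 | sodium pentacarbonyl{[5-(benzyloxy)-6-[3,5-bis(benzyloxy)-4-methoxyphenyl]-4-oxo-4H-pyran-3-yl]carbonyl}chromate | [Na+].[O-]C(c1coc(-c2cc(OCc3ccccc3)c(OC)c(OCc3ccccc3)c2)c(OCc2ccccc2)c1=O)=[Cr](=C=O)(=C=O)(=C=O)(=C=O)=C=O | intermediate
17 | pentacarbonyl{methoxy[5-(benzyloxy)-6-[3,5-bis(benzyloxy)-4-methoxyphenyl]-4-oxo-4H-pyran-3-yl]methylidene}chromium | COC(c1coc(-c2cc(OCc3ccccc3)c(OC)c(OCc3ccccc3)c2)c(OCc2ccccc2)c1=O)=[Cr](=C=O)(=C=O)(=C=O)(=C=O)=C=O | intermediate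
18 | 2-ethynyl-4,4,5,5-tetramethyl-1,3,2-dioxaborolane | C#CB1OC(C)(C)C(C)(C)O1 | starting material
19 | tricarbonylchromium complex of 20, Cr(CO)3 bound η6 to ring A | COc1cc(B2OC(C)(C)C(C)(C)O2)c(O)c2oc(-c3cc(OCc4ccccc4)c(OC)c(OCc4ccccc4)c3)c(OCc3ccccc3)c(=O)c12.O=C=[Cr](=C=O)=C=O | intermediate
20 | 3-(benzyloxy)-2-[3,5-bis(benzyloxy)-4-methoxyphenyl]-8-hydroxy-5-methoxy-7-(4,4,5,5-tetramethyl-1,3,2-dioxaborolan-2-yl)-4H-chromen-4-one | COc1cc(B2OC(C)(C)C(C)(C)O2)c(O)c2oc(-c3cc(OCc4ccccc4)c(OC)c(OCc4ccccc4)c3)c(OCc3ccccc3)c(=O)c12 | intermediate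
21 | 3,8-bis(benzyloxy)-2-[3,5-bis(benzyloxy)-4-methoxyphenyl]-5-methoxy-7-(4,4,5,5-tetramethyl-1,3,2-dioxaborolan-2-yl)-4H-chromen-4-one | COc1cc(B2OC(C)(C)C(C)(C)O2)c(OCc2ccccc2)c2oc(-c3cc(OCc4ccccc4)c(OC)c(OCc4ccccc4)c3)c(OCc3ccccc3)c(=O)c12 | intermediate
22 | 3,8-bis(benzyloxy)-2-[3,5-bis(benzyloxy)-4-methoxyphenyl]-7-hydroxy-5-methoxy-4H-chromen-4-one | COc1cc(O)c(OCc2ccccc2)c2oc(-c3cc(OCc4ccccc4)c(OC)c(OCc4ccccc4)c3)c(OCc3ccccc3)c(=O)c12 | intermediate
23 | 3,8-bis(benzyloxy)-2-[3,5-bis(benzyloxy)-4-methoxyphenyl]-5,7-dimethoxy-4H-chromen-4-one | COc1cc(OC)c(OCc2ccccc2)c2oc(-c3cc(OCc4ccccc4)c(OC)c(OCc4ccccc4)c3)c(OCc3ccccc3)c(=O)c12 | intermediate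
24 | 8-(benzyloxy)-2-[3,5-bis(benzyloxy)-4-methoxyphenyl]-3,5-dihydroxy-7-methoxy-4H-chromen-4-one | COc1cc(O)c2c(=O)c(O)c(-c3cc(OCc4ccccc4)c(OC)c(OCc4ccccc4)c3)oc2c1OCc1ccccc1 | intermediate
25 | 2-(3,5-dihydroxy-4-methoxyphenyl)-3,5,8-trihydroxy-7-methoxy-4H-chromen-4-one | COc1cc(O)c2c(=O)c(O)c(-c3cc(O)c(OC)c(O)c3)oc2c1O | target

Total step count: 14. Longest linear sequence: 12 steps (1, 2, 5-14 from 1; equally 3, 4, 5-14 from 5).

Steps most likely to fail

Step 9 (the labelled step).
- What may go wrong: the electron-poor carbene may decompose, by loss of chromium or by attack at pyran C2, before it takes up the alkyne.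
- The alkyne may also insert in the reverse sense. Boron is a π-acceptor and is electronically favoured next to the enol-ether carbon, which would put boron at C6.
- The vinylcarbene may instead divert to five-membered ring products.
- Fallback: it uses known chemistry only, buys ring A instead of building it, sets out from 4 and returns at 25.
- The polyanion of bought 1-(2,6-dihydroxy-4-methoxyphenyl)ethan-1-one F1, formed with excess LiN(SiMe3)2 in THF, is C-acylated by 4 to the 1,3-diketone F2. p-Toluenesulfonic acid in hot toluene cyclodehydrates this to the 5-hydroxy-7-methoxyflavone F3.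
- Elbs persulfate oxidation (K2S2O8, aq. KOH/pyridine) attacks para to the 5-phenolate and gives the potassium 8-sulfate F4. Warm dilute HCl hydrolyses it to the 5,8-dihydroxyflavone F5.
- Exhaustive benzylation (BnBr, K2CO3, DMF, 80 °C) gives the 5,8-bis(benzyl ether) F6, and dimethyldioxirane hydroxylates C3 to the protected flavonol F7. Hydrogenolysis under the conditions of step 14 then gives 25.

Step 8.
- What may go wrong: the strongly reducing chromate dianion may transfer an electron or add in conjugate fashion at pyran C2 instead of substituting at the acyl chloride. The ring carbonyl may also be methylated to a pyrylium salt.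
- Fallback: it forms the chromium-carbon bond from a carbon nucleophile and Cr(CO)6, sets out from 13 and returns at 17.
- 13 and sodium 2-thioxopyridin-1(2H)-olate (NaC5H4NOS) give the Barton ester F8. Heating with CHI3 in toluene converts it by Barton decarboxylative iodination to the 5-iodopyranone F9, so ring B never meets an electrophilic halogen.
- Iodine-magnesium exchange with iPrMgCl·LiCl in THF at -40 °C gives the pyranonylmagnesium chloride F10. Addition to Cr(CO)6 gives the chloromagnesium acyl chromate F11, and MeOTf converts this to 17.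

Step 13.
- What may go wrong: cleavage at O5 may stall once magnesium is locked in the O3/O4 chelate, or further ethers may be lost when the reaction is forced.
- Fallback: the C5 methyl group is removed oxidatively through the para C5/C8 relationship, with no Lewis acid. It sets out from 20 and returns at 25.
- Buffered H2O2 oxidation of 20 with O8 left free gives the 7,8-catechol F12. One equivalent of MeI with Li2CO3 in DMF methylates the more acidic 7-hydroxyl group and gives the 8-hydroxy-5,7-dimethoxyflavone F13.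
- PhI(OAc)2 in MeCN/H2O at 0 °C oxidises the 4-methoxyphenol unit with loss of methanol to the 7-methoxyflavone-5,8-quinone F14. H2 over Pd/C reduces the quinone to the hydroquinone and cleaves the three benzyl ethers in one operation, giving 25.

Further compounds
F1 | step 9 | 1-(2,6-dihydroxy-4-methoxyphenyl)ethan-1-one (bought) | CC(=O)c1c(O)cc(OC)cc1O
F2 | step 9 | 1-[3,5-bis(benzyloxy)-4-methoxyphenyl]-3-(2,6-dihydroxy-4-methoxyphenyl)propane-1,3-dione | COc1cc(O)c(C(=O)CC(=O)c2cc(OCc3ccccc3)c(OC)c(OCc3ccccc3)c2)c(O)c1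
F3 | step 9 | 2-[3,5-bis(benzyloxy)-4-methoxyphenyl]-5-hydroxy-7-methoxy-4H-chromen-4-one | COc1cc(O)c2c(=O)cc(-c3cc(OCc4ccccc4)c(OC)c(OCc4ccccc4)c3)oc2c1
F4 | step 9 | potassium 2-[3,5-bis(benzyloxy)-4-methoxyphenyl]-5-hydroxy-7-methoxy-4-oxo-4H-chromen-8-yl sulfate | COc1cc(O)c2c(=O)cc(-c3cc(OCc4ccccc4)c(OC)c(OCc4ccccc4)c3)oc2c1OS(=O)(=O)[O-].[K+]
F5 | step 9 | 2-[3,5-bis(benzyloxy)-4-methoxyphenyl]-5,8-dihydroxy-7-methoxy-4H-chromen-4-one | COc1cc(O)c2c(=O)cc(-c3cc(OCc4ccccc4)c(OC)c(OCc4ccccc4)c3)oc2c1O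
F6 | step 9 | 5,8-bis(benzyloxy)-2-[3,5-bis(benzyloxy)-4-methoxyphenyl]-7-methoxy-4H-chromen-4-one | COc1cc(OCc2ccccc2)c2c(=O)cc(-c3cc(OCc4ccccc4)c(OC)c(OCc4ccccc4)c3)oc2c1OCc1ccccc1
F7 | step 9 | 5,8-bis(benzyloxy)-2-[3,5-bis(benzyloxy)-4-methoxyphenyl]-3-hydroxy-7-methoxy-4H-chromen-4-one | COc1cc(OCc2ccccc2)c2c(=O)c(O)c(-c3cc(OCc4ccccc4)c(OC)c(OCc4ccccc4)c3)oc2c1OCc1ccccc1
F8 | step 8 | 2-thioxopyridin-1(2H)-yl 5-(benzyloxy)-6-[3,5-bis(benzyloxy)-4-methoxyphenyl]-4-oxo-4H-pyran-3-carboxylate | O=C(On1ccccc1=S)c1coc(-c2cc(OCc3ccccc3)c(OC)c(OCc3ccccc3)c2)c(OCc2ccccc2)c1=O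
F9 | step 8 | 3-(benzyloxy)-2-[3,5-bis(benzyloxy)-4-methoxyphenyl]-5-iodo-4H-pyran-4-one | O=c1c(I)coc(-c2cc(OCc3ccccc3)c(OC)c(OCc3ccccc3)c2)c1OCc1ccccc1
F10 | step 8 | [5-(benzyloxy)-6-[3,5-bis(benzyloxy)-4-methoxyphenyl]-4-oxo-4H-pyran-3-yl]magnesium chloride | O=c1c([Mg]Cl)coc(-c2cc(OCc3ccccc3)c(OC)c(OCc3ccccc3)c2)c1OCc1ccccc1
F11 | step 8 | chloromagnesium pentacarbonyl{[5-(benzyloxy)-6-[3,5-bis(benzyloxy)-4-methoxyphenyl]-4-oxo-4H-pyran-3-yl]carbonyl}chromate | Cl[Mg]OC(c1coc(-c2cc(OCc3ccccc3)c(OC)c(OCc3ccccc3)c2)c(OCc2ccccc2)c1=O)=[Cr](=C=O)(=C=O)(=C=O)(=C=O)=C=O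
F12 | step 13 | 3-(benzyloxy)-2-[3,5-bis(benzyloxy)-4-methoxyphenyl]-7,8-dihydroxy-5-methoxy-4H-chromen-4-one | COc1cc(O)c(O)c2oc(-c3cc(OCc4ccccc4)c(OC)c(OCc4ccccc4)c3)c(OCc3ccccc3)c(=O)c12
F13 | step 13 | 3-(benzyloxy)-2-[3,5-bis(benzyloxy)-4-methoxyphenyl]-8-hydroxy-5,7-dimethoxy-4H-chromen-4-one | COc1cc(OC)c(O)c2oc(-c3cc(OCc4ccccc4)c(OC)c(OCc4ccccc4)c3)c(OCc3ccccc3)c(=O)c12
F14 | step 13 | 3-(benzyloxy)-2-[3,5-bis(benzyloxy)-4-methoxyphenyl]-7-methoxy-4H-chromene-4,5,8-trione | COC1=CC(=O)c2c(oc(-c3cc(OCc4ccccc4)c(OC)c(OCc4ccccc4)c3)c(OCc3ccccc3)c2=O)C1=O
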